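**Plan**

- Retrosynthesis: the four MOM ethers are removed first. Ring C is then cut at C4–C4a and O1–C8a in one operation, to an (S)-beta-silyloxy ester and a 3,5-dioxygenated benzyne. C2–C3 is cut next (acetate aldol) to the ring B aldehyde, and last the two aryl–prenyl bonds.
- Forward: ring B is present from the start and is prenylated at C5′ (Stille coupling) and C2′ (directed lithiation). The aldol adds C3/C4 and sets C2. Ring A arrives from phloroglucinol as an aryne, and ring C is closed last by C4–C4a bond formation, followed by global MOM removal.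
- Stereochemistry: the single stereocenter C2 (S) comes from a catalyst-controlled Si-face Mukaiyama aldol. It is carried through with retention because the C2–O bond is never broken.
- Enabling feature: ring A is a 1,3,5-trioxygenated benzene in which C4a lies between C8a (bearing O1) and C5 (bearing oxygen). In the aryne C4a≡C8a the C5 oxygen therefore directs an O-nucleophile to C8a and places the carbanion on C4a. Ring C is a beta-aryloxy ketone, so the ester carbonyl (C4) of a beta-oxy ester sits where that carbanion closes a six-membered ring.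

Key step: step 8

Assumption: silyl ketene acetal 10 is taken as a catalogue reagent; it is otherwise one step from methyl acetate (LDA, TMSCl).

**Route**

Step 1
Reactants: 1 3-bromo-4,5-dihydroxybenzaldehyde
Product: 2 3-bromo-4,5-bis(methoxymethoxy)benzaldehyde
Conditions: MOMCl (2.5 equiv), i-Pr2NEt, CH2Cl2, 0 °C to rt
Reagents that add atoms: chloromethyl methyl ether (MOMCl), COCCl
Why: Twofold O-alkylation of the catechol (Williamson-type acetal formation); MOM should survive the organolithium, fluoride and palladium steps and leave under mild acid at the end.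

Step 2
Reactants: 2 3-bromo-4,5-bis(methoxymethoxy)benzaldehyde; 3 tributyl(3-methylbut-2-en-1-yl)stannane
Product: 4 3,4-bis(methoxymethoxy)-5-(3-methylbut-2-en-1-yl)benzaldehyde
Conditions: Pd(PPh3)4 (5 mol%), LiCl, DMF, 90 °C
Reagents that add atoms: none
Why: Stille coupling (oxidative addition of zerovalent palladium to the aryl bromide, transmetalation from tin, reductive elimination at the unsubstituted allyl terminus) should give the linear prenyl arene under neutral conditions that tolerate the aldehyde and the MOM ethers.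

Step 3
Reactants: 4 3,4-bis(methoxymethoxy)-5-(3-methylbut-2-en-1-yl)benzaldehyde; 5 1-bromo-3-methylbut-2-ene (prenyl bromide)
Product: 9 3,4-bis(methoxymethoxy)-2,5-bis(3-methylbut-2-en-1-yl)benzaldehyde, via lithium alpha-amino alkoxide 6 (not isolated), via C2 aryllithium 7 (not isolated), via prenylated amino alkoxide 8 (not isolated)
Conditions: LiN(Me)CH2CH2NMe2 (from MeNHCH2CH2NMe2 and n-BuLi), THF, −20 °C; n-BuLi (3 equiv), −20 °C; CuBr·SMe2 (10 mol%), 5, −78 °C to rt; H2O
Reagents that add atoms: none
Why: Directed ortho-metalation with in situ aldehyde protection: the lithium alpha-amino alkoxide masks the aldehyde and, together with the 3-OMOM group, should direct n-BuLi to C2 (the only C–H flanked by two directing groups), and the aryllithium is then allylated at the primary carbon of prenyl bromide under copper catalysis.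

Step 4
Reactants: 9 3,4-bis(methoxymethoxy)-2,5-bis(3-methylbut-2-en-1-yl)benzaldehyde; 10 1-methoxy-1-(trimethylsilyloxy)ethene
Product: 11 methyl (3S)-3-[3,4-bis(methoxymethoxy)-2,5-bis(3-methylbut-2-en-1-yl)phenyl]-3-(trimethylsilyloxy)propanoate
Conditions: Ti(O-i-Pr)4 (3 mol%), chiral N-(3-bromo-5-tert-butylsalicylidene)-2-amino-2′-hydroxy-1,1′-binaphthyl (3 mol%), 3,5-di-tert-butylsalicylic acid (3 mol%), Et2O, −10 °C; filtration through Et3N-deactivated silica
Reagents that add atoms: none
Why: Catalytic asymmetric Mukaiyama aldol addition: the chiral titanium complex binds the aldehyde, the ligand antipode is chosen so that the ketene acetal adds to the Si face (which gives the (S)-carbinol, the future C2), and silyl transfer to the aldolate delivers the trimethylsilyl ether directly.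

Step 5
Reactants: 12 phloroglucinol (benzene-1,3,5-triol)
Product: 13 3,5-bis(methoxymethoxy)phenol
Conditions: MOMCl (2.0 equiv), i-Pr2NEt, DMF, 0 °C to rt; chromatography
Reagents that add atoms: chloromethyl methyl ether (MOMCl), COCCl
Why: Statistical twofold O-alkylation of the symmetrical triol, in which the mono- and tris-ethers should be separable and recyclable.

Step 6
Reactants: 13 3,5-bis(methoxymethoxy)phenol
Product: 14 2-bromo-3,5-bis(methoxymethoxy)phenol
Conditions: NBS (1.0 equiv), i-Pr2NH (10 mol%), CH2Cl2, −78 °C to 0 °C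
Reagents that add atoms: N-bromosuccinimide, O=C1CCC(=O)N1Br
Why: Electrophilic aromatic bromination of a very electron-rich phenol; the two ortho positions are equivalent, and amine-mediated delivery of bromine through the phenol OH should favour them over the more hindered position between the two OMOM groups.

Step 7
Reactants: 14 2-bromo-3,5-bis(methoxymethoxy)phenol
Product: 17 3,5-bis(methoxymethoxy)-2-(trimethylsilyl)phenyl trifluoromethanesulfonate, via aryl trimethylsilyl ether 15 (not isolated), via lithium 2-silylphenoxide 16 (not isolated)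
Conditions: (Me3Si)2NH, THF, 65 °C, then evaporation; n-BuLi, THF, −78 °C; Tf2O, −78 °C to rt
Reagents that add atoms: hexamethyldisilazane, C[Si](C)(C)N[Si](C)(C)C; trifluoromethanesulfonic anhydride, O=S(=O)(OS(=O)(=O)C(F)(F)F)C(F)(F)F
Why: O-silylation, bromine–lithium exchange and a 1,3 O-to-C silyl shift of the ortho-lithio aryl silyl ether (retro-Brook rearrangement) should give phenoxide 16, which is triflated in the same flask to the aryne precursor.

Step 8
Reactants: 11 methyl (3S)-3-[3,4-bis(methoxymethoxy)-2,5-bis(3-methylbut-2-en-1-yl)phenyl]-3-(trimethylsilyloxy)propanoate; 17 3,5-bis(methoxymethoxy)-2-(trimethylsilyl)phenyl trifluoromethanesulfonate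
Product: 21 (2S)-5,7-bis(methoxymethoxy)-2-[3,4-bis(methoxymethoxy)-2,5-bis(3-methylbut-2-en-1-yl)phenyl]chroman-4-one, via cesium alkoxide 18 (not isolated), via aryne 19 (not isolated), via aryl anion 20 (not isolated)
Conditions: CsF (1.3 equiv), 18-crown-6, THF, 0 °C to rt, 17 (1.3 equiv) added slowly
Reagents that add atoms: none
Why: Proposed new method: fluoride frees alkoxide 18 from the silyl ether and aryne 19 from 17; 18 adds to the aryne carbon remote from the neighbouring OMOM group (future C8a), and the aryl anion 20 that appears at the future C4a, with no O–H in the flask to quench it, attacks the methyl ester and expels methoxide, which forms the C4–C4a bond and closes ring C. The closest known reaction types are the aryne annulation of salicylate esters to xanthones (phenoxide addition, then acylation of the aryl anion by the ester) and the formal insertions of arynes into N–acyl and C–acyl bonds; a silyl-masked aliphatic alkoxide and an aliphatic ester have not been used in this way. Ring C closes in a 6-exo-trig addition of the aryl anion to the ester carbonyl, and the strain of the aryne triple bond drives the whole event. No stereocenter is formed; the C2–O bond of 11 is never broken, so C2 is carried over with retention as (S). The step needs regioselective O–aryl bond formation, secured by the inductive effect of the OMOM oxygen next to the aryne (attack at the distal carbon, carbanion next to oxygen), and it needs acylation to outrun proton transfer and E1cB loss of the new aryloxy group, secured by the silyl mask (no O–H) and by the fact that the only base is used up in the event that creates the leaving group. The expelled methoxide should be taken up at silicon by 17 or 11, which releases the next aryne or alkoxide and leaves no free base to open ring C of the product.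

Step 9
Reactants: 21 (2S)-5,7-bis(methoxymethoxy)-2-[3,4-bis(methoxymethoxy)-2,5-bis(3-methylbut-2-en-1-yl)phenyl]chroman-4-one
Product: 22 sigmoidin A, (2S)-2-[3,4-dihydroxy-2,5-bis(3-methylbut-2-en-1-yl)phenyl]-5,7-dihydroxychroman-4-one
Conditions: 3 M aq. HCl, MeOH, 45 °C
Reagents that add atoms: none
Why: Acid-catalysed acetal exchange of the four MOM ethers with methanol; C2 should hold because flavanones open to chalcones under base and not under dilute acid, and the prenyl groups should survive because chroman formation needs stronger acid or more heat.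

**Compound list**

1 | 3-bromo-4,5-dihydroxybenzaldehyde | O=Cc1cc(O)c(O)c(Br)c1 | starting material
2 | 3-bromo-4,5-bis(methoxymethoxy)benzaldehyde | O=Cc1cc(OCOC)c(OCOC)c(Br)c1 | intermediate
3 | tributyl(3-methylbut-2-en-1-yl)stannane | CCCC[Sn](CCCC)(CCCC)CC=C(C)C | starting material
4 | 3,4-bis(methoxymethoxy)-5-(3-methylbut-2-en-1-yl)benzaldehyde | O=Cc1cc(OCOC)c(OCOC)c(CC=C(C)C)c1 | intermediate
5 | 1-bromo-3-methylbut-2-ene (prenyl bromide) | CC(C)=CCBr | starting material
6 | lithium alpha-amino alkoxide of 4 (adduct of 4 with lithium N,N,N′-trimethylethylenediamide) | [Li]OC(N(C)CCN(C)C)c1cc(OCOC)c(OCOC)c(CC=C(C)C)c1 | intermediate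
7 | C2-lithiated alpha-amino alkoxide | [Li]OC(N(C)CCN(C)C)c1cc(CC=C(C)C)c(OCOC)c(OCOC)c1[Li] | intermediate
8 | C2-prenylated alpha-amino alkoxide | [Li]OC(N(C)CCN(C)C)c1cc(CC=C(C)C)c(OCOC)c(OCOC)c1CC=C(C)C | intermediate
9 | 3,4-bis(methoxymethoxy)-2,5-bis(3-methylbut-2-en-1-yl)benzaldehyde | O=Cc1cc(CC=C(C)C)c(OCOC)c(OCOC)c1CC=C(C)C | intermediate
10 | 1-methoxy-1-(trimethylsilyloxy)ethene | COC(=C)O[Si](C)(C)C | starting material
11 | methyl (3S)-3-[3,4-bis(methoxymethoxy)-2,5-bis(3-methylbut-2-en-1-yl)phenyl]-3-(trimethylsilyloxy)propanoate | CC(C)=CCc1cc([C@@H](O[Si](C)(C)C)CC(=O)OC)c(CC=C(C)C)c(OCOC)c1OCOC | intermediate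
12 | phloroglucinol (benzene-1,3,5-triol) | Oc1cc(O)cc(O)c1 | starting material
13 | 3,5-bis(methoxymethoxy)phenol | COCOc1cc(O)cc(OCOC)c1 | intermediate
14 | 2-bromo-3,5-bis(methoxymethoxy)phenol | COCOc1cc(O)c(Br)c(OCOC)c1 | intermediate
15 | [2-bromo-3,5-bis(methoxymethoxy)phenoxy]trimethylsilane | COCOc1cc(O[Si](C)(C)C)c(Br)c(OCOC)c1 | intermediate
16 | lithium 3,5-bis(methoxymethoxy)-2-(trimethylsilyl)phenoxide | COCOc1cc([O-])c([Si](C)(C)C)c(OCOC)c1.[Li+] | intermediate
17 | 3,5-bis(methoxymethoxy)-2-(trimethylsilyl)phenyl trifluoromethanesulfonate | COCOc1cc(OS(=O)(=O)C(F)(F)F)c([Si](C)(C)C)c(OCOC)c1 | intermediate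
18 | cesium (S)-alkoxide of the hydroxy ester (desilylated 11) | CC(C)=CCc1cc([C@@H]([O-])CC(=O)OC)c(CC=C(C)C)c(OCOC)c1OCOC.[Cs+] | intermediate
19 | 3,5-bis(methoxymethoxy)benzyne | COCOC1=CC(OCOC)=CC#C1 | intermediate
20 | cesium aryl anion of the (S)-beta-aryloxy ester (carbanion at the future C4a) | CC(C)=CCc1cc([C@@H](Oc2cc(OCOC)cc(OCOC)[c-]2)CC(=O)OC)c(CC=C(C)C)c(OCOC)c1OCOC.[Cs+] | intermediate
21 | (2S)-5,7-bis(methoxymethoxy)-2-[3,4-bis(methoxymethoxy)-2,5-bis(3-methylbut-2-en-1-yl)phenyl]chroman-4-one | CC(C)=CCc1cc([C@@H]2CC(=O)c3c(OCOC)cc(OCOC)cc3O2)c(CC=C(C)C)c(OCOC)c1OCOC | intermediate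
22 | sigmoidin A, (2S)-2-[3,4-dihydroxy-2,5-bis(3-methylbut-2-en-1-yl)phenyl]-5,7-dihydroxychroman-4-one | CC(C)=CCc1cc([C@@H]2CC(=O)c3c(O)cc(O)cc3O2)c(CC=C(C)C)c(O)c1O | target

**Step count**

Total: 9 steps. Longest linear sequence: 6 steps (steps 1, 2, 3, 4, 8, 9); the aryne branch (steps 5 to 7) joins at step 8.

**Steps most likely to fail**

1. Step 8 (proposed new method). What may go wrong:
   - proton transfer to the aryl anion before it acylates, which would stop at the open aryl ether;
   - retro-aldol cleavage of the free alkoxide;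
   - base-induced opening of ring C after closure, with loss of configuration at C2.

   Fallback (known chemistry): it sets out from aldehyde 9 and comes back at 21. The aldol of step 4, run with the antipodal ligand, would give the (R)-silyl ether F1, and citric acid in MeOH the (R)-hydroxy ester F2. Me(MeO)NH·HCl and i-PrMgCl (THF, −20 °C) would turn this into the (R)-hydroxy N-methoxy-N-methylamide F3. A Mitsunobu reaction with bromophenol 14 (PPh3, DIAD, toluene, 0 °C) would form the O–C2 bond with inversion and give the (S)-bromoaryl ether F4. n-BuLi at −78 °C would exchange the bromine to the aryllithium F5, which would close ring C by a Parham cyclization on the amide to the lithium hemiaminal F6; aqueous work-up would give 21.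

2. Step 3. What may go wrong: competing deprotonation at the benzylic–allylic CH2 of the C5 prenyl group or at C6 instead of C2, and addition of n-BuLi to an incompletely masked aldehyde.

   Fallback: it sets out from 1 and comes back at 9, with no organolithium step. Br2/NaOAc in AcOH should brominate ortho to the 3-OH group, between CHO and OH (the position taken in the related 3-hydroxy-4-methoxybenzaldehyde), to give 2,5-dibromo-3,4-dihydroxybenzaldehyde F7. MOMCl/i-Pr2NEt would give 2,5-dibromo-3,4-bis(methoxymethoxy)benzaldehyde F8. A twofold Stille coupling with 3 (Pd(PPh3)4, DMF, 100 °C) would install both prenyl groups and give 9.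

3. Step 4. What may go wrong: poor facial selectivity with this ortho-substituted, electron-rich aldehyde, and loss of the trimethylsilyl group during isolation.

   Fallback: it sets out from 9 and comes back at 11. The lithium enolate of methyl acetate (LDA, THF, −78 °C) would add to 9 to give the lithium aldolate F9 and, after work-up, the racemic hydroxy ester F10. Oxidation with the periodinane DMP would give the beta-keto ester F11. Asymmetric transfer hydrogenation with RuCl[(S,S)-TsDPEN](p-cymene) in HCO2H/Et3N is expected to reduce the aryl ketone to the (S)-carbinol and leave the prenyl alkenes alone, giving the (S)-hydroxy ester F12. TMSCl/imidazole would return 11.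

Further compounds
F1 | step 8 | methyl (3R)-3-[3,4-bis(methoxymethoxy)-2,5-bis(3-methylbut-2-en-1-yl)phenyl]-3-(trimethylsilyloxy)propanoate | CC(C)=CCc1cc([C@H](O[Si](C)(C)C)CC(=O)OC)c(CC=C(C)C)c(OCOC)c1OCOC
F2 | step 8 | methyl (3R)-3-[3,4-bis(methoxymethoxy)-2,5-bis(3-methylbut-2-en-1-yl)phenyl]-3-hydroxypropanoate | CC(C)=CCc1cc([C@H](O)CC(=O)OC)c(CC=C(C)C)c(OCOC)c1OCOC
F3 | step 8 | (3R)-3-[3,4-bis(methoxymethoxy)-2,5-bis(3-methylbut-2-en-1-yl)phenyl]-3-hydroxy-N-methoxy-N-methylpropanamide | CC(C)=CCc1cc([C@H](O)CC(=O)N(C)OC)c(CC=C(C)C)c(OCOC)c1OCOC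
F4 | step 8 | (3S)-3-[2-bromo-3,5-bis(methoxymethoxy)phenoxy]-3-[3,4-bis(methoxymethoxy)-2,5-bis(3-methylbut-2-en-1-yl)phenyl]-N-methoxy-N-methylpropanamide | CC(C)=CCc1cc([C@@H](Oc2cc(OCOC)cc(OCOC)c2Br)CC(=O)N(C)OC)c(CC=C(C)C)c(OCOC)c1OCOC
F5 | step 8 | aryllithium from F4 (lithium in place of bromine) | CC(C)=CCc1cc([C@@H](Oc2cc(OCOC)cc(OCOC)c2[Li])CC(=O)N(C)OC)c(CC=C(C)C)c(OCOC)c1OCOC
F6 | step 8 | lithium hemiaminal of 21 (C4 carrying OLi and N(OMe)Me) | CC(C)=CCc1cc([C@@H]2CC(O[Li])(N(C)OC)c3c(OCOC)cc(OCOC)cc3O2)c(CC=C(C)C)c(OCOC)c1OCOC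
F7 | step 3 | 2,5-dibromo-3,4-dihydroxybenzaldehyde | O=Cc1cc(Br)c(O)c(O)c1Br
F8 | step 3 | 2,5-dibromo-3,4-bis(methoxymethoxy)benzaldehyde | O=Cc1cc(Br)c(OCOC)c(OCOC)c1Br
F9 | step 4 | lithium aldolate, racemic (lithium alkoxide of F10) | CC(C)=CCc1cc(C(O[Li])CC(=O)OC)c(CC=C(C)C)c(OCOC)c1OCOC
F10 | step 4 | methyl 3-[3,4-bis(methoxymethoxy)-2,5-bis(3-methylbut-2-en-1-yl)phenyl]-3-hydroxypropanoate, racemic | CC(C)=CCc1cc(C(O)CC(=O)OC)c(CC=C(C)C)c(OCOC)c1OCOC
F11 | step 4 | methyl 3-[3,4-bis(methoxymethoxy)-2,5-bis(3-methylbut-2-en-1-yl)phenyl]-3-oxopropanoate | CC(C)=CCc1cc(C(=O)CC(=O)OC)c(CC=C(C)C)c(OCOC)c1OCOC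
F12 | step 4 | methyl (3S)-3-[3,4-bis(methoxymethoxy)-2,5-bis(3-methylbut-2-en-1-yl)phenyl]-3-hydroxypropanoate | CC(C)=CCc1cc([C@@H](O)CC(=O)OC)c(CC=C(C)C)c(OCOC)c1OCOC
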